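The readings are simulated with constants of no real substance; scatter was added.

We have to pick a bath for one recipe, 20 °C or 35 °C, and we judge it by the share of target among the products.

in all of them: starting material 0.80 M
- Thursday's: first nucleophile 0.88 M; second nucleophile 0.40 M; temperature 15 °C; run made earlier
- Wednesday's: first nucleophile 0.88 M; second nucleophile 1.6 M; temperature 28 °C; run made earlier
- Monday's: first nucleophile 0.44 M; second nucleophile 0.80 M; temperature 15 °C; run made earlier
- red: first nucleophile 0.880 M; second nucleophile 0.800 M; temperature 20 °C; time 2.0 min
- green: first nucleophile 0.880 M; second nucleophile 0.800 M; temperature 35 °C; time 2.0 min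

- Thursday's (time / s: target / %, other capture product / %): 10.0: 3.7, 1.8; 25.0: 11.7, 4.6; 50.0: 21.2, 8.2; 80.0: 29.7, 12.5
- Wednesday's (time / s: target / %, other capture product / %): 10.0: 12.2, 16.9; 25.0: 22.7, 34.0; 50.0: 26.5, 45.1; 80.0: 27.3, 49.4
- Monday's (time / s: target / %, other capture product / %): 10.0: 1.7, 3.0; 12.0: 3.8, 2.6; 30.0: 7.6, 10.2; 80.0: 16.0, 25.2

(readings scatter by 0.5 percentage points)

- the flask that comes out highest in share of target in all that became target or other capture product or solvolysis product, or "all alike" when all lie within 1.5 percentage points (red / green / all alike)
- share of target in all that became target or other capture product or solvolysis product, red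
- share of target in all that became target or other capture product or solvolysis product, green

We weigh the products by what competes for the intermediate. The other capture product gets the charged [second nucleophile], the target gets the charged [first nucleophile] times a factor ρ, and the solvolysis product gets a weight w in molar:

share = ρ[first nucleophile] / (ρ[first nucleophile] + [second nucleophile] + w)

Which number has to be known well? The charges are given, and in this rule time and temperature enter only through ρ and w. As a trial, with ρ at 1 and w equal to [second nucleophile], the share is 35.5 %. Raising ρ by a factor of 2 moves it by 17 percentage points, and raising w by the same factor moves it by 8.7 points, so ρ counts for more.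

Target over other capture product at the last reading, times charged second over charged first, reads:

Thursday: 1.08
Wednesday: 1.00
Monday: 1.15

Monday and Thursday, at one temperature, differ by 0.0700. Thursday and Wednesday, at 15 °C and 28 °C, differ by 0.0800, so we read no temperature trend. We take the mean 1.08 as ρ, an overall selectivity factor: target per other capture product at equal charges, as read at the last reading of a run. Thursday's target was still rising up to that reading, from 21.2 % to 29.7 %, so carrying ρ to the asked time is our assumption. Taking Wednesday's last reading as the end, the missing part is solvolysis product, which gives w = 0.755 M. Our reckoning then gives 37.9 % for each flask, so we expect them alike.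

The forecast differs: red highest, 35.5 % (32 % to 39 %) for red and 29.5 % (25 % to 34 %) for green, on the ground “Warming therefore wastes first nucleophile faster than intermediate forms”.

The flasks give 37.4 % for red and 37.0 % for green: all alike.

    first nucleophile + intermediate → target (k = 0.400 M⁻¹ s⁻¹, Ea = 52.0 kJ mol⁻¹)
    intermediate → solvolysis product (k = 0.110 s⁻¹, Ea = 67.0 kJ mol⁻¹)
    first nucleophile ⇌ dormant form (K = 2.70, k = 0.00700 s⁻¹, Ea = 71.0 kJ mol⁻¹, ΔH = −61.0 kJ mol⁻¹)
    second nucleophile + intermediate → other capture product (k = 0.250 M⁻¹ s⁻¹, Ea = 45.0 kJ mol⁻¹)
    2 first nucleophile → homo dimer (k = 0.00580 M⁻¹ s⁻¹, Ea = 71.0 kJ mol⁻¹)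
    starting material → intermediate (k = 0.0190 s⁻¹, Ea = 86.0 kJ mol⁻¹)
    (constants at 20 °C)

At the asked time red still holds 10.2 % of its starting material and green 0 %. The factor ρ, taken from the products at that time, is 0.908 in red and 1.08 in green. For the neighbour of red charged with 0.53 M of first nucleophile, 1.08 and w give 26.9 %, and that flask gives 27.7 %.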